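In a closed, stirred vessel the starting material may go two ways on: one molecule closes to the ring, or two join to the open dimer. The ring can then go on to the over-reaction product.

| setting | alder | birch | flask |
|---|---|---|---|
| starting material | 0.50 M | 1 M | 0.50 M |
| remark | the very flask that is asked about, followed so far | run made earlier |  |
| time |  |  | 2.5 h |

alder run (percent of the starting material charged)

| time / min | open dimer / % | ring / % |
|---|---|---|
| 6.00 | 73.8 | 6.5 |
| 10.0 | 74.2 | 1.8 |
| 15.0 | 75.6 | 1.3 |
| 25.0 | 76.3 | 0 |
| 50.0 | 75.0 | 0 |
| 80.0 | 73.2 | 0 |

birch run (percent of the starting material charged)

| time / h | open dimer / % | ring / % |
|---|---|---|
| 0.417 | 83.6 | 0 |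
| 0.833 | 83.5 | 0 |
| 1.33 | 83.6 | 0 |
| 1.50 | 83.4 | 0 |
| 2.00 | 83.3 | 1.1 |
| 2.50 | 81.5 | 0 |

(scatter of a reading: 1 percentage point)

- percent here means starting material units held: one open dimer counts as two
- what may be going on: starting material -> ring; 2 starting material -> open dimer; ring -> over-reaction product
- the reaction counts as stopped when no species that holds the starting material changes by six tenths of a point or more over the second half of the time

1. why nothing more happens at 2.5 h, or that something still does (forward and back rates have come level / all of the starting material has reacted / it is still moving)
2. the open dimer standing at 2.5 h, as a percentage of the starting material charged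
3. amount of ring if the flask were left three thousand times as long, in percent of the starting material charged

We can turn two settings. Take time first. In the alder run, the flask we are asked about, the open dimer reads between 73.2% and 76.3% from 6.00 min to 80.0 min. The ring reads 6.5% at 6.00 min and 0% from 25.0 min on, so by hand, waiting should add no open dimer and bring back no ring.

Now take the charge. If ring closure goes with the concentration S and pairing with its square, the open dimer takes the share S/(S + c) of whatever is used, where c is the concentration at which the two ways run level. Adding that share up as S falls from the charge to zero is one integral, with x = charge/c:

yield = 1 − ln(1 + x)/x

The birch readings average 83.2%, and x = 17 gives 83.0%. Read from these scattered readings, that puts at 0.0588 M the crossover concentration, where both ways use starting material equally fast. For this flask x, the selectivity factor at the start, is 8.50, so we commit to 73.5%; the alder readings average 74.7%.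

The forecast answers all of the starting material has reacted, with ring 0%. For the open dimer, “Pooling the two gives about” 74.3%, which is higher than our figure.

The flask gives all of the starting material has reacted, open dimer 73.7%, and ring 0%.

    starting material → ring (k = 0.0164 /s)
    2 starting material → open dimer (k = 0.141 /M/s)
    ring → over-reaction product (k = 0.00401 /s)

Our 73.5% lies 0.20 percentage points under the flask's value. Time leaves the open dimer where it is: it still stands at 73.7% after 25.0 h. Now take the neighbouring flask, charged with 0.12 M. The same crossover concentration gives x = 2.04, and so a yield of 45.5%. That neighbour ends with 45.7% of open dimer and 54.3% of over-reaction product.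

The data come from a simulation on assumed constants.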